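**Retrosynthetic overview**

1. The target is cut at its two ester C–O bonds into acetate, (R)-solketal and decalin acid 20 (acetate last); the side chain is cut at C5–C1′, as an enol triflate of C5 ketone 14 plus a homoprenylzinc reagent (C4a is quaternary, so 14 enolises only toward C6).
2. Feature used: with the decalin numbered C1 (CH–CO2R), C2 (CH–Me), C3, C4, C4a and C8a (methylated fusion carbons) and C5–C8 (rest of ring B), the ring-A bonds C1–C2 and C4a–C8a are the two bonds of a cyclohexene retron once C3=C4 is present, and its enoate half (C1=C8a) and diene half (C2=C3–C4=C4a) are already linked by C5–C6–C7–C8.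
3. Key disconnection: thermal intramolecular Diels–Alder reaction of open-chain trienoate 10, whose single stereocentre (a silyloxy carbinol, the future C5) selects the diene face and is later oxidised to the C5 ketone.
4. Trienoate 10 comes from a B-alkyl Suzuki coupling of (E)-enol triflate 8 (from methyl acetoacetate) with the 9-BBN adduct of silyl ether 6, which comes from asymmetric allylboration of dienal 3 (crotonaldehyde plus a formyl ylide).
5. Ring order: rings A and B are closed together in step 6; no other ring is built (the dioxolane arrives with solketal and is opened in step 14).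

Key step: step 6

Remark: the glycerol carbon is taken as (S) as drawn (1-O-acyl-3-O-acetyl-sn-glycerol), which corresponds to acylating commercial (R)-solketal at its free primary hydroxyl without touching that carbon; "(+)-Ipc2B(allyl)" means the reagent made from (−)-α-pinene, as defined by its SMILES.

**Route**

Step 1
Reactants: 1 (E)-but-2-enal (crotonaldehyde); 2 2-(triphenylphosphoranylidene)propanal
Product: 3 (2E,4E)-2-methylhexa-2,4-dienal
Conditions: PhMe, 90 °C, excess 1
Reagents that add atoms: none
Why: Wittig olefination with a formyl-stabilised ylide should react once with the unhindered enal and give the (E)-trisubstituted alkene, extending the (E)-alkene of 1 to the (2E,4E)-dienal.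

Step 2
Reactants: 3 (2E,4E)-2-methylhexa-2,4-dienal
Product: 5 (4R,5E,7E)-5-methylnona-1,5,7-trien-4-ol, via borinate ester 4 (not isolated)
Conditions: (+)-Ipc2B(allyl), Et2O, −78 °C; then NaOH, H2O2, 0 °C → rt
Reagents that add atoms: (+)-B-allyldiisopinocampheylborane, C=CCB([C@H]1C[C@H]2C[C@@H]([C@@H]1C)C2(C)C)[C@H]1C[C@H]2C[C@@H]([C@@H]1C)C2(C)C
Why: Brown asymmetric allylboration through a chair-like six-membered transition state; the isopinocampheyl groups from (−)-α-pinene are expected to direct the allyl group to the Re face of the α-branched enal, setting the (4R) carbinol (future decalin C5), and only 1,2-addition is open to an allylborane.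

Step 3
Reactants: 5 (4R,5E,7E)-5-methylnona-1,5,7-trien-4-ol
Product: 6 tert-butyldimethyl{[(4R,5E,7E)-5-methylnona-1,5,7-trien-4-yl]oxy}silane
Conditions: TBSCl, imidazole, DMF, rt
Reagents that add atoms: tert-butyldimethylsilyl chloride, CC(C)(C)[Si](C)(C)Cl
Why: Imidazole-promoted silylation of a secondary allylic alcohol; the bulky silyl ether is the steering group for step 6 and is inert to boranes, palladium and heat.

Step 4
Reactants: 7 methyl 3-oxobutanoate (methyl acetoacetate)
Product: 8 methyl (2E)-3-{[(trifluoromethyl)sulfonyl]oxy}but-2-enoate (triflate trans to the ester)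
Conditions: Tf2O, aq. Me4NOH, hexane, 5 °C
Reagents that add atoms: trifluoromethanesulfonic anhydride, O=S(=O)(OS(=O)(=O)C(F)(F)F)C(F)(F)F
Why: O-Triflation of the β-keto ester enolate under biphasic hydroxide conditions; the non-chelating tetramethylammonium counter-ion should favour the extended enolate and hence the (E)-enol triflate, whereas a chelating lithium base would give the (Z)-isomer.

Step 5
Reactants: 6 tert-butyldimethyl{[(4R,5E,7E)-5-methylnona-1,5,7-trien-4-yl]oxy}silane; 8 methyl (2E)-3-{[(trifluoromethyl)sulfonyl]oxy}but-2-enoate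
Product: 10 methyl (2E,7R,8E,10E)-7-[(tert-butyldimethylsilyl)oxy]-3,8-dimethyldodeca-2,8,10-trienoate, via alkylborane 9 (not isolated)
Conditions: 9-BBN, THF, 0 °C → rt; then 8, Pd(dppf)Cl2 (5 mol%), AsPh3, Cs2CO3, DMF/H2O, rt
Reagents that add atoms: none
Why: 9-BBN should hydroborate the monosubstituted terminal alkene much faster than the conjugated, more substituted diene and place boron on the terminal carbon, and the B-alkyl Suzuki–Miyaura coupling with the enol triflate proceeds with retention of the (E)-geometry.

Step 6
Reactants: 10 methyl (2E,7R,8E,10E)-7-[(tert-butyldimethylsilyl)oxy]-3,8-dimethyldodeca-2,8,10-trienoate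
Product: 11 methyl (1S,2R,4aS,5R,8aR)-5-[(tert-butyldimethylsilyl)oxy]-2,4a,8a-trimethyl-1,2,4a,5,6,7,8,8a-octahydronaphthalene-1-carboxylate (cis-fused; ester cis to the C8a methyl and trans to the C2 methyl; silyloxy trans to the C4a methyl)
Conditions: BHT (cat.), degassed 1,2-dichlorobenzene (0.01 M), 190 °C, sealed tube
Reagents that add atoms: none
Why: The reaction is a concerted thermal [4+2] cycloaddition, suprafacial on both the C2=C3 enoate and the C8=C9–C10=C11 diene of 10, which forms decalin bonds C1–C2 and C4a–C8a; the closest known reaction type is the thermal intramolecular Diels–Alder reaction of ester-terminated 1,7,9-decatrienes. Ring A is closed as the new cyclohexene by the cycloaddition proper, and ring B is closed in the same event as a six-membered carbocycle, the four-carbon tether C5–C8 being completed by the C4a–C8a bond (fused, bicyclo[4.4.0] mode). C1 and C8a are controlled by the (2E)-enoate geometry (ester cis to the C8a methyl), C2 and C4a by the (8E,10E)-diene geometry (C2 methyl trans to the C4a methyl), and the relation between the two pairs by the ester-exo, tether-endo topology, which gives the cis ring fusion with the ester trans to the C2 methyl. The absolute sense of these four centres is controlled by the C5 silyloxy stereocentre: its C–H bond should lie in the diene plane next to the C4a methyl (least allylic 1,2-strain), so that the tether reaches one diene face while the silyloxy group points to the other, anti to the forming C4a–C8a bond and pseudo-equatorial on ring B. The step therefore needs exo (cis-fused) selectivity on that face; what should favour it is that the chair-like tether of the cis mode carries only one axial angular methyl whereas the trans mode carries two, while the endo preference of an enoate is weak at this temperature. The possible adducts are diastereomers and are to be separated here, before C5 is oxidised.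

Step 7
Reactants: 11 methyl (1S,2R,4aS,5R,8aR)-5-[(tert-butyldimethylsilyl)oxy]-2,4a,8a-trimethyl-1,2,4a,5,6,7,8,8a-octahydronaphthalene-1-carboxylate
Product: 12 methyl (1S,2R,4aS,5R,8aR)-5-[(tert-butyldimethylsilyl)oxy]-2,4a,8a-trimethyldecahydronaphthalene-1-carboxylate
Conditions: H2 (1 atm), PtO2, EtOAc, rt
Reagents that add atoms: none
Why: Heterogeneous hydrogenation of the only C=C bond (cis-disubstituted C3=C4) creates no stereocentre; platinum is chosen over palladium because it causes little double-bond migration, which would endanger the C2 stereocentre.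

Step 8
Reactants: 12 methyl (1S,2R,4aS,5R,8aR)-5-[(tert-butyldimethylsilyl)oxy]-2,4a,8a-trimethyldecahydronaphthalene-1-carboxylate
Product: 13 methyl (1S,2R,4aS,5R,8aR)-5-hydroxy-2,4a,8a-trimethyldecahydronaphthalene-1-carboxylate
Conditions: HF (48% aq.), MeCN, rt → 40 °C
Reagents that add atoms: none
Why: Fluoride-driven Si–O cleavage of the hindered secondary silyl ether under mildly acidic conditions that leave the methyl ester untouched; C1 and C5 are anti across the ring fusion, so lactonisation is not expected.

Step 9
Reactants: 13 methyl (1S,2R,4aS,5R,8aR)-5-hydroxy-2,4a,8a-trimethyldecahydronaphthalene-1-carboxylate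
Product: 14 methyl (1S,2R,4aS,8aR)-2,4a,8a-trimethyl-5-oxodecahydronaphthalene-1-carboxylate
Conditions: (n-Pr4N)RuO4 (5 mol%), NMO, 4 Å MS, CH2Cl2, rt
Reagents that add atoms: none
Why: Ley–Griffith oxidation of the secondary alcohol under neutral conditions erases the sacrificial C5 stereocentre and gives a ketone with α-hydrogens only at C6.

Step 10
Reactants: 14 methyl (1S,2R,4aS,8aR)-2,4a,8a-trimethyl-5-oxodecahydronaphthalene-1-carboxylate
Product: 16 methyl (1S,2R,4aS,8aR)-2,4a,8a-trimethyl-5-{[(trifluoromethyl)sulfonyl]oxy}-1,2,3,4,4a,7,8,8a-octahydronaphthalene-1-carboxylate, via potassium enolate 15 (not isolated)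
Conditions: KN(SiMe3)2, THF, −78 °C; then PhNTf2, −78 → 0 °C
Reagents that add atoms: N-phenylbis(trifluoromethanesulfonimide), O=S(=O)(N(c1ccccc1)S(=O)(=O)C(F)(F)F)C(F)(F)F
Why: Kinetic deprotonation at C6, the only enolisable position of the ketone and far more acidic than the hindered ester α-hydrogen at C1, followed by O-sulfonylation of the enolate gives the C5=C6 enol triflate regiospecifically.

Step 11
Reactants: 16 methyl (1S,2R,4aS,8aR)-2,4a,8a-trimethyl-5-{[(trifluoromethyl)sulfonyl]oxy}-1,2,3,4,4a,7,8,8a-octahydronaphthalene-1-carboxylate; 17 5-bromo-2-methylpent-2-ene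
Product: 19 methyl (1S,2R,4aR,8aR)-2,4a,8a-trimethyl-5-(4-methylpent-3-en-1-yl)-1,2,3,4,4a,7,8,8a-octahydronaphthalene-1-carboxylate, via alkylzinc bromide 18 (not isolated)
Conditions: 17, Zn dust (activated with BrCH2CH2Br and Me3SiCl), LiCl, THF, 50 °C; then 16, Pd(dppf)Cl2 (5 mol%), THF, 60 °C
Reagents that add atoms: none
Why: Negishi cross-coupling: LiCl-assisted zinc insertion into the primary bromide gives an ester-tolerant alkylzinc, and the wide-bite-angle dppf ligand on palladium favours reductive elimination over β-hydride elimination, so the C5–C1′ bond forms with the alkene fixed at C5=C6.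

Step 12
Reactants: 19 methyl (1S,2R,4aR,8aR)-2,4a,8a-trimethyl-5-(4-methylpent-3-en-1-yl)-1,2,3,4,4a,7,8,8a-octahydronaphthalene-1-carboxylate
Product: 20 (1S,2R,4aR,8aR)-2,4a,8a-trimethyl-5-(4-methylpent-3-en-1-yl)-1,2,3,4,4a,7,8,8a-octahydronaphthalene-1-carboxylic acid
Conditions: NaSEt, DMF, 90 °C; then aq. HCl to pH 3
Reagents that add atoms: none
Why: SN2 dealkylation at the methyl carbon by thiolate, not acyl substitution, cleaves the hindered ester that would resist saponification; the C1 ester is already in its thermodynamically preferred equatorial position, so base should not erode it.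

Step 13
Reactants: 20 (1S,2R,4aR,8aR)-2,4a,8a-trimethyl-5-(4-methylpent-3-en-1-yl)-1,2,3,4,4a,7,8,8a-octahydronaphthalene-1-carboxylic acid; 21 (R)-solketal, [(4R)-2,2-dimethyl-1,3-dioxolan-4-yl]methanol
Product: 22 [(4S)-2,2-dimethyl-1,3-dioxolan-4-yl]methyl (1S,2R,4aR,8aR)-2,4a,8a-trimethyl-5-(4-methylpent-3-en-1-yl)-1,2,3,4,4a,7,8,8a-octahydronaphthalene-1-carboxylate
Conditions: PPh3, DIAD, THF, 0 °C → rt
Reagents that add atoms: none
Why: Mitsunobu esterification: the carboxylate attacks the activated primary carbon of solketal (SN2 at CH2), so the steric shielding of the acyl carbon does not matter and the dioxolane stereocentre is not touched (its descriptor changes from R to S only through priorities).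

Step 14
Reactants: 22 [(4S)-2,2-dimethyl-1,3-dioxolan-4-yl]methyl ester of acid 20
Product: 23 (2S)-2,3-dihydroxypropyl (1S,2R,4aR,8aR)-2,4a,8a-trimethyl-5-(4-methylpent-3-en-1-yl)-1,2,3,4,4a,7,8,8a-octahydronaphthalene-1-carboxylate
Conditions: AcOH/H2O (4:1), 40 °C
Reagents that add atoms: none
Why: Acid-catalysed acetal hydrolysis under weak-acid conditions that should not protonate the two trisubstituted alkenes (a 1,5-diene prone to cationic cyclisation in strong acid) and that keep migration of the hindered acyl group slow.

Step 15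
Reactants: 23 (2S)-2,3-dihydroxypropyl ester of acid 20
Product: 24 (2S)-3-(acetyloxy)-2-hydroxypropyl (1S,2R,4aR,8aR)-2,4a,8a-trimethyl-5-(4-methylpent-3-en-1-yl)-1,2,3,4,4a,7,8,8a-octahydronaphthalene-1-carboxylate (target)
Conditions: AcCl (1.05 equiv), 2,4,6-collidine, CH2Cl2, −78 °C
Reagents that add atoms: acetyl chloride, CC(Cl)=O
Why: Kinetically controlled acylation at low temperature with a hindered pyridine base should discriminate the primary from the secondary hydroxyl (primary-selective acetylation of a 1,2-diol), leaving the C2 hydroxyl free.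

**Compound list**

1 | (E)-but-2-enal (crotonaldehyde) | C/C=C/C=O | starting material
2 | 2-(triphenylphosphoranylidene)propanal | CC(C=O)=P(c1ccccc1)(c1ccccc1)c1ccccc1 | starting material
3 | (2E,4E)-2-methylhexa-2,4-dienal | C/C=C/C=C(\C)C=O | intermediate
4 | (4R,5E,7E)-5-methylnona-1,5,7-trien-4-yl diisopinocampheylborinate | C/C=C/C=C(\C)[C@@H](CC=C)OB([C@H]1C[C@H]2C[C@@H]([C@@H]1C)C2(C)C)[C@H]1C[C@H]2C[C@@H]([C@@H]1C)C2(C)C | intermediate
5 | (4R,5E,7E)-5-methylnona-1,5,7-trien-4-ol | C/C=C/C=C(\C)[C@H](O)CC=C | intermediate
6 | tert-butyldimethyl{[(4R,5E,7E)-5-methylnona-1,5,7-trien-4-yl]oxy}silane | C/C=C/C=C(\C)[C@H](O[Si](C)(C)C(C)(C)C)CC=C | intermediate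
7 | methyl 3-oxobutanoate (methyl acetoacetate) | CC(=O)CC(=O)OC | starting material
8 | methyl (2E)-3-{[(trifluoromethyl)sulfonyl]oxy}but-2-enoate | C/C(OS(=O)(=O)C(F)(F)F)=C\C(=O)OC | intermediate
9 | 9-[(4R,5E,7E)-4-[(tert-butyldimethylsilyl)oxy]-5-methylnona-5,7-dien-1-yl]-9-borabicyclo[3.3.1]nonane | C/C=C/C=C(\C)[C@H](O[Si](C)(C)C(C)(C)C)CCCB1C2CCCC1CCC2 | intermediate
10 | methyl (2E,7R,8E,10E)-7-[(tert-butyldimethylsilyl)oxy]-3,8-dimethyldodeca-2,8,10-trienoate | C/C=C/C=C(\C)[C@H](O[Si](C)(C)C(C)(C)C)CCC/C(C)=C/C(=O)OC | intermediate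
11 | methyl (1S,2R,4aS,5R,8aR)-5-[(tert-butyldimethylsilyl)oxy]-2,4a,8a-trimethyl-1,2,4a,5,6,7,8,8a-octahydronaphthalene-1-carboxylate | COC(=O)[C@H]1[C@H](C)C=C[C@]2(C)[C@H](O[Si](C)(C)C(C)(C)C)CCC[C@]12C | intermediate
12 | methyl (1S,2R,4aS,5R,8aR)-5-[(tert-butyldimethylsilyl)oxy]-2,4a,8a-trimethyldecahydronaphthalene-1-carboxylate | COC(=O)[C@H]1[C@H](C)CC[C@]2(C)[C@H](O[Si](C)(C)C(C)(C)C)CCC[C@]12C | intermediate
13 | methyl (1S,2R,4aS,5R,8aR)-5-hydroxy-2,4a,8a-trimethyldecahydronaphthalene-1-carboxylate | COC(=O)[C@H]1[C@H](C)CC[C@]2(C)[C@H](O)CCC[C@]12C | intermediate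
14 | methyl (1S,2R,4aS,8aR)-2,4a,8a-trimethyl-5-oxodecahydronaphthalene-1-carboxylate | COC(=O)[C@H]1[C@H](C)CC[C@]2(C)C(=O)CCC[C@]12C | intermediate
15 | potassium enolate of 14 (C5–O−, C5=C6) | COC(=O)[C@H]1[C@H](C)CC[C@]2(C)C([O-])=CCC[C@]12C.[K+] | intermediate
16 | methyl (1S,2R,4aS,8aR)-2,4a,8a-trimethyl-5-{[(trifluoromethyl)sulfonyl]oxy}-1,2,3,4,4a,7,8,8a-octahydronaphthalene-1-carboxylate | COC(=O)[C@H]1[C@H](C)CC[C@]2(C)C(OS(=O)(=O)C(F)(F)F)=CCC[C@]12C | intermediate
17 | 5-bromo-2-methylpent-2-ene | CC(C)=CCCBr | starting material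
18 | (4-methylpent-3-en-1-yl)zinc bromide | CC(C)=CCC[Zn]Br | intermediate
19 | methyl (1S,2R,4aR,8aR)-2,4a,8a-trimethyl-5-(4-methylpent-3-en-1-yl)-1,2,3,4,4a,7,8,8a-octahydronaphthalene-1-carboxylate | COC(=O)[C@H]1[C@H](C)CC[C@]2(C)C(CCC=C(C)C)=CCC[C@]12C | intermediate
20 | (1S,2R,4aR,8aR)-2,4a,8a-trimethyl-5-(4-methylpent-3-en-1-yl)-1,2,3,4,4a,7,8,8a-octahydronaphthalene-1-carboxylic acid | OC(=O)[C@H]1[C@H](C)CC[C@]2(C)C(CCC=C(C)C)=CCC[C@]12C | intermediate
21 | (R)-solketal, [(4R)-2,2-dimethyl-1,3-dioxolan-4-yl]methanol | CC1(C)OC[C@H](O1)CO | starting material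
22 | [(4S)-2,2-dimethyl-1,3-dioxolan-4-yl]methyl (1S,2R,4aR,8aR)-2,4a,8a-trimethyl-5-(4-methylpent-3-en-1-yl)-1,2,3,4,4a,7,8,8a-octahydronaphthalene-1-carboxylate | CC1(C)OC[C@H](O1)COC(=O)[C@H]2[C@H](C)CC[C@]3(C)C(CCC=C(C)C)=CCC[C@]23C | intermediate
23 | (2S)-2,3-dihydroxypropyl (1S,2R,4aR,8aR)-2,4a,8a-trimethyl-5-(4-methylpent-3-en-1-yl)-1,2,3,4,4a,7,8,8a-octahydronaphthalene-1-carboxylate | OC[C@H](O)COC(=O)[C@H]1[C@H](C)CC[C@]2(C)C(CCC=C(C)C)=CCC[C@]12C | intermediate
24 | (2S)-3-(acetyloxy)-2-hydroxypropyl (1S,2R,4aR,8aR)-2,4a,8a-trimethyl-5-(4-methylpent-3-en-1-yl)-1,2,3,4,4a,7,8,8a-octahydronaphthalene-1-carboxylate | CC(=O)OC[C@H](O)COC(=O)[C@H]1[C@H](C)CC[C@]2(C)C(CCC=C(C)C)=CCC[C@]12C | target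

**Step count and risks**

Total steps: 15. Longest linear sequence: 14 steps (steps 1, 2, 3, 5 and 6 to 15; step 4 is a one-step branch).

The three steps most likely to fail:

1. Step 6 (key step). The cycloaddition must join two fully substituted carbons through a diene whose inside position carries a methyl group. It may therefore be slower than a [1,5]-hydrogen shift from that methyl into the diene, or than general thermal decay. If it does proceed, the ester-endo (trans-fused) mode may compete with the required exo mode, and the silyloxy group may discriminate the diene faces incompletely, which would lower the enantiomeric purity of 14 unless the diastereomers are separated. The fallback sets out from 7 and 6 and returns at 11; it removes the need for exo selectivity. Compound 7 is triflated under chelation control (Tf2O, saturated aq. LiOH, toluene, 5 °C) to the (Z)-enol triflate F1. F1 is coupled with borane 9 (from 6) as in step 5 to give the (2Z)-trienoate F2. In F2 the ester and the tether are cis on the dienophile, so the ordinary ester-endo mode coincides with the tether-endo, cis-fused mode. It is enforced at low temperature with Et2AlCl (CH2Cl2, −40 → 0 °C) and should give the C1 epimer of the cycloadduct, 1-epi-11 F3. In F3 the ester is axial and syn to C5 across ring A, so equilibration with NaOMe in MeOH at 65 °C should move it to the equatorial position trans to the C2 methyl, which is 11.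

2. Step 11. Oxidative addition at the enol triflate, which is flanked by the quaternary C4a, may be slow, so that hydrolysis of the triflate, protodemetalation of 18 or β-hydride elimination and reduction take over. The fallback sets out from 14 and 17 and returns at 19; it adds the chain to the carbonyl group instead. Bromide 17 is converted (Mg, THF) into the Grignard reagent F4 and transmetalated with anhydrous CeCl3 to the organocerium reagent F5. F5 should add to the ketone of 14 at −78 °C in preference to the ester and without enolisation, giving tertiary alcohol F6 (C5 configuration immaterial). Syn-dehydration of F6 with the Burgess reagent (methyl N-(triethylammoniumsulfonyl)carbamate, PhMe, 70 °C) can remove only a C6 or a side-chain hydrogen because C4a is quaternary, and should give 19 after separation from any exocyclic alkene isomer.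

3. Step 15. Discrimination between the two hydroxyl groups may be incomplete (diacetate formation), and the acetyl group may migrate to O2 during reaction or chromatography. The fallback sets out from 20 and returns at 24; it installs the acetate by an epoxide opening that needs no hydroxyl discrimination. Mitsunobu esterification of 20 with (R)-glycidol (OC[C@@H]1CO1; PPh3, DIAD, THF) gives the glycidyl ester F7. Regioselective opening at the terminal epoxide carbon with acetic acid (i-Pr2NEt, catalytic trivalent cobalt complex (salen)Co(OAc), salen = N,N′-bis(3,5-di-tert-butylsalicylidene)cyclohexane-1,2-diamine, rt) should give 24 directly.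

Further compounds
F1 | step 6 | methyl (2Z)-3-{[(trifluoromethyl)sulfonyl]oxy}but-2-enoate | C/C(OS(=O)(=O)C(F)(F)F)=C/C(=O)OC
F2 | step 6 | methyl (2Z,7R,8E,10E)-7-[(tert-butyldimethylsilyl)oxy]-3,8-dimethyldodeca-2,8,10-trienoate | C/C=C/C=C(\C)[C@H](O[Si](C)(C)C(C)(C)C)CCC/C(C)=C\C(=O)OC
F3 | step 6 | methyl (1R,2R,4aS,5R,8aR)-5-[(tert-butyldimethylsilyl)oxy]-2,4a,8a-trimethyl-1,2,4a,5,6,7,8,8a-octahydronaphthalene-1-carboxylate | COC(=O)[C@@H]1[C@H](C)C=C[C@]2(C)[C@H](O[Si](C)(C)C(C)(C)C)CCC[C@]12C
F4 | step 11 | (4-methylpent-3-en-1-yl)magnesium bromide | CC(C)=CCC[Mg]Br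
F5 | step 11 | dichloro(4-methylpent-3-en-1-yl)cerium | CC(C)=CCC[Ce](Cl)Cl
F6 | step 11 | methyl (1S,2R,4aS,8aR)-5-hydroxy-2,4a,8a-trimethyl-5-(4-methylpent-3-en-1-yl)decahydronaphthalene-1-carboxylate (C5 not defined) | COC(=O)[C@H]1[C@H](C)CC[C@]2(C)C(O)(CCC=C(C)C)CCC[C@]12C
F7 | step 15 | [(2S)-oxiran-2-yl]methyl (1S,2R,4aR,8aR)-2,4a,8a-trimethyl-5-(4-methylpent-3-en-1-yl)-1,2,3,4,4a,7,8,8a-octahydronaphthalene-1-carboxylate | C1O[C@@H]1COC(=O)[C@H]1[C@H](C)CC[C@]2(C)C(CCC=C(C)C)=CCC[C@]12C
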